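Everything rests on disconnecting C3–C4 of ring C, the bond between the benzylic carbon C3 that carries the chromene (ring B) and the aroyl carbon C4 of ring A. Both carbons are electrophilic by nature and sit at the two ends of the O1–C2 ether, which tethers them for a six-membered closure. A nickel-catalysed, manganese-driven reductive acyl–benzyl coupling forms this bond, closes ring C and sets C3 enantioconvergently in one operation. Its precursor is a racemic tribenzyl-protected 2-(2-chloro-2-arylethoxy)benzoyl chloride, assembled by O-alkylation of a salicylate with a chromenyl bromomethyl ketone and generated under neutral conditions just before use. BCl3 debenzylation ends the route.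

Key step: step 8

Remarks on the chemistry:
- Flavonoid numbering is used (O1, C2, C3, C4 in ring C; ring A is the phloroglucinol-derived ring; ring B is the benzene ring of the chromene).
- Compound 3 is purchased; it is also one Williamson step from 2,4-dihydroxyacetophenone.
- The chromene has to be annulated through the chelated 2-hydroxyl of the acetophenone with the 4-hydroxyl already benzylated. Propargylation of free 2,4-dihydroxyacetophenone goes to the 4-hydroxyl and would end in the 6-acyl-5-hydroxychromene, not the 8-substituted 5-oxychromene of ring B.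
- The bis(oxazoline) antipode that induces 3S is assigned from the first run.

Step 1
Reactants: 1 methyl 2,4,6-trihydroxybenzoate
Product: 2 methyl 2,4-bis(benzyloxy)-6-hydroxybenzoate
Conditions: BnBr (2.05 equiv), K2CO3, acetone, reflux
Reagents that add atoms: benzyl bromide, BrCc1ccccc1
Why: Williamson ether synthesis; the 4-hydroxyl and one ortho hydroxyl are alkylated, while the last ortho hydroxyl is hydrogen-bonded to the ester carbonyl and should react much more slowly, so two equivalents should stop at the dibenzyl ether (any tribenzyl ether is separable).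

Step 2
Reactants: 3 1-[4-(benzyloxy)-2-hydroxyphenyl]ethan-1-one; 4 3-chloro-3-methylbut-1-yne
Product: 5 1-{4-(benzyloxy)-2-[(2-methylbut-3-yn-2-yl)oxy]phenyl}ethan-1-one
Conditions: DBU, CuCl2·2H2O (1 mol %), MeCN, 0 °C to rt
Reagents that add atoms: none
Why: Copper-catalysed propargylic substitution of a tertiary propargylic chloride by a phenoxide; DBU breaks the chelate, and the only free hydroxyl is the one that must carry the ether.

Step 3
Reactants: 5 1-{4-(benzyloxy)-2-[(2-methylbut-3-yn-2-yl)oxy]phenyl}ethan-1-one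
Product: 6 1-[5-(benzyloxy)-2,2-dimethyl-2H-chromen-8-yl]ethan-1-one
Conditions: N,N-diethylaniline, 170 °C
Reagents that add atoms: none
Why: Aromatic propargyl Claisen rearrangement followed by enolisation, 1,5-hydrogen shift and oxa-6π electrocyclisation; the only free ortho position lies between the two oxygens, so the 8-acetyl-5-benzyloxy chromene should be the sole regioisomer.

Step 4
Reactants: 6 1-[5-(benzyloxy)-2,2-dimethyl-2H-chromen-8-yl]ethan-1-one
Product: 8 2-bromo-1-[5-(benzyloxy)-2,2-dimethyl-2H-chromen-8-yl]ethan-1-one, via trimethylsilyl enol ether 7 (not isolated)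
Conditions: LiHMDS, TMSCl, THF, −78 °C; then NBS, −78 to 0 °C
Reagents that add atoms: N-bromosuccinimide, O=C1CCC(=O)N1Br
Why: Kinetic enolate formation, O-silylation and electrophilic bromination of the silyl enol ether; the enol ether is far more nucleophilic than the chromene alkene or the arene, so bromine should go only to the methyl carbon.

Step 5
Reactants: 2 methyl 2,4-bis(benzyloxy)-6-hydroxybenzoate; 8 2-bromo-1-[5-(benzyloxy)-2,2-dimethyl-2H-chromen-8-yl]ethan-1-one
Product: 9 methyl 2,4-bis(benzyloxy)-6-{2-[5-(benzyloxy)-2,2-dimethyl-2H-chromen-8-yl]-2-oxoethoxy}benzoate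
Conditions: K2CO3, DMF, rt
Reagents that add atoms: none
Why: Williamson SN2 displacement on an α-bromo ketone builds the O1–C2 tether; carbonate at room temperature should not trigger Dieckmann-type attack of the ketone enolate on the hindered ester.

Step 6
Reactants: 9 methyl 2,4-bis(benzyloxy)-6-{2-[5-(benzyloxy)-2,2-dimethyl-2H-chromen-8-yl]-2-oxoethoxy}benzoate
Product: 11 rac-2,4-bis(benzyloxy)-6-{2-[5-(benzyloxy)-2,2-dimethyl-2H-chromen-8-yl]-2-hydroxyethoxy}benzoic acid, via racemic hydroxy ester 10 (not isolated)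
Conditions: NaBH4, THF/MeOH, 0 °C; then 4 M aq KOH, reflux; dilute HCl to pH 4–5, 0 °C
Reagents that add atoms: potassium hydroxide, [K+].[OH-]
Why: Borohydride reduces only the ketone (a racemic carbinol is wanted), and hot hydroxide then saponifies the di-ortho-substituted methyl ester; benzyl ethers, the aryl ether and the chromene are base-stable, and cold, mild acidification spares the electron-rich benzylic alcohol.

Step 7
Reactants: 11 rac-2,4-bis(benzyloxy)-6-{2-[5-(benzyloxy)-2,2-dimethyl-2H-chromen-8-yl]-2-hydroxyethoxy}benzoic acid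
Product: 12 rac-2,4-bis(benzyloxy)-6-{2-[5-(benzyloxy)-2,2-dimethyl-2H-chromen-8-yl]-2-chloroethoxy}benzoyl chloride (crude, used at once)
Conditions: 1-chloro-N,N,2-trimethylprop-1-en-1-amine (2.5 equiv), CH2Cl2, 0 °C to rt, 11 added to the reagent; volatiles removed in vacuo
Reagents that add atoms: 1-chloro-N,N,2-trimethylprop-1-en-1-amine, CC(C)=C(Cl)N(C)C
Why: The α-chloroenamine converts carboxylic acids into acid chlorides and alcohols into chlorides under neutral conditions with an amide as the only by-product, so no HCl reaches the chromene; inverse addition into excess reagent should consume both hydroxyls before the hindered acid chloride can acylate the carbinol.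

Step 8
Reactants: 12 rac-2,4-bis(benzyloxy)-6-{2-[5-(benzyloxy)-2,2-dimethyl-2H-chromen-8-yl]-2-chloroethoxy}benzoyl chloride
Product: 13 (3S)-5,7-bis(benzyloxy)-3-[5-(benzyloxy)-2,2-dimethyl-2H-chromen-8-yl]-2,3-dihydro-4H-chromen-4-one
Conditions: NiCl2(dme) (15 mol %), 2,2'-(propane-2,2-diyl)bis(4-phenyl-4,5-dihydro-1,3-oxazole) (18 mol %, whichever enantiomer leads to the 3S ketone), Mn powder (3 equiv), 3 Å MS, DMA/THF 3:7, 20 °C, slow addition of 12 at high dilution
Reagents that add atoms: none
Why: Proposed new method: manganese reduces the NiCl2(dme)–bis(oxazoline) complex to zerovalent nickel, which inserts into the aroyl C–Cl bond; low-valent nickel abstracts chlorine from the benzylic chloride to give a planar C3 radical, the divalent aroylnickel captures it, and reductive elimination from trivalent nickel forges C3–C4, manganese returning the monovalent nickel to the cycle. The closest known reaction type is the intermolecular nickel-catalysed enantioselective reductive cross-coupling of acid chlorides with racemic secondary benzylic chlorides; the tether and the use of an aroyl chloride are new. Ring C closes as a six-membered ring by C–C reductive elimination from a seven-membered acyl(benzyl)nickelacycle, formally a 6-exo-trig attack of C3 on the C4 acyl carbon. C3 is set by the catalyst alone: radical formation erases the configuration of racemic 12, and the chiral ligand on nickel decides which face of the radical, flanked by the unlike ring B aryl and CH2–O1 groups, is bonded (ligand antipode chosen as in the remarks). The step needs cross-selectivity between the two C–Cl bonds (the sp2 acyl chloride adds oxidatively, the weak benzylic C–Cl gives the radical), ring closure over dimerisation (O1–C2 tether, slow addition, high dilution), and radical capture faster than decarbonylation of the aroylnickel or loss of the β-aryloxy group (manganese forms no benzylic organometallic). No base is present, so the new α-aryl ketone stereocentre should persist, and the benzyl ethers and the chromene alkene are not expected to engage the catalyst.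

Step 9
Reactants: 13 (3S)-5,7-bis(benzyloxy)-3-[5-(benzyloxy)-2,2-dimethyl-2H-chromen-8-yl]-2,3-dihydro-4H-chromen-4-one
Product: 14 (3S)-5,7-dihydroxy-3-(5-hydroxy-2,2-dimethyl-2H-chromen-8-yl)-2,3-dihydro-4H-chromen-4-one
Conditions: BCl3 (6 equiv), pentamethylbenzene (10 equiv), CH2Cl2, −78 to −40 °C; MeOH quench at −78 °C
Reagents that add atoms: none
Why: Lewis-acid debenzylation of aryl benzyl ethers with a non-basic arene as benzyl cation scavenger (Friedel–Crafts capture); it needs no hydrogen, so the chromene alkene is not reduced, and it is base-free and cold, so C3 should keep its configuration.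

Compound list
1 | methyl 2,4,6-trihydroxybenzoate | COC(=O)c1c(O)cc(O)cc1O | starting material
2 | methyl 2,4-bis(benzyloxy)-6-hydroxybenzoate | COC(=O)c1c(O)cc(OCc2ccccc2)cc1OCc1ccccc1 | intermediate
3 | 1-[4-(benzyloxy)-2-hydroxyphenyl]ethan-1-one | CC(=O)c1ccc(OCc2ccccc2)cc1O | starting material
4 | 3-chloro-3-methylbut-1-yne | CC(C)(Cl)C#C | starting material
5 | 1-{4-(benzyloxy)-2-[(2-methylbut-3-yn-2-yl)oxy]phenyl}ethan-1-one | CC(=O)c1ccc(OCc2ccccc2)cc1OC(C)(C)C#C | intermediate
6 | 1-[5-(benzyloxy)-2,2-dimethyl-2H-chromen-8-yl]ethan-1-one | CC(=O)c1ccc(OCc2ccccc2)c2C=CC(C)(C)Oc12 | intermediate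
7 | {1-[5-(benzyloxy)-2,2-dimethyl-2H-chromen-8-yl]ethenyloxy}trimethylsilane | C=C(O[Si](C)(C)C)c1ccc(OCc2ccccc2)c2C=CC(C)(C)Oc12 | intermediate (not isolated)
8 | 2-bromo-1-[5-(benzyloxy)-2,2-dimethyl-2H-chromen-8-yl]ethan-1-one | O=C(CBr)c1ccc(OCc2ccccc2)c2C=CC(C)(C)Oc12 | intermediate
9 | methyl 2,4-bis(benzyloxy)-6-{2-[5-(benzyloxy)-2,2-dimethyl-2H-chromen-8-yl]-2-oxoethoxy}benzoate | COC(=O)c1c(OCc2ccccc2)cc(OCc2ccccc2)cc1OCC(=O)c1ccc(OCc2ccccc2)c2C=CC(C)(C)Oc12 | intermediate
10 | methyl rac-2,4-bis(benzyloxy)-6-{2-[5-(benzyloxy)-2,2-dimethyl-2H-chromen-8-yl]-2-hydroxyethoxy}benzoate | COC(=O)c1c(OCc2ccccc2)cc(OCc2ccccc2)cc1OCC(O)c1ccc(OCc2ccccc2)c2C=CC(C)(C)Oc12 | intermediate (not isolated)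
11 | rac-2,4-bis(benzyloxy)-6-{2-[5-(benzyloxy)-2,2-dimethyl-2H-chromen-8-yl]-2-hydroxyethoxy}benzoic acid | OC(=O)c1c(OCc2ccccc2)cc(OCc2ccccc2)cc1OCC(O)c1ccc(OCc2ccccc2)c2C=CC(C)(C)Oc12 | intermediate
12 | rac-2,4-bis(benzyloxy)-6-{2-[5-(benzyloxy)-2,2-dimethyl-2H-chromen-8-yl]-2-chloroethoxy}benzoyl chloride | O=C(Cl)c1c(OCc2ccccc2)cc(OCc2ccccc2)cc1OCC(Cl)c1ccc(OCc2ccccc2)c2C=CC(C)(C)Oc12 | intermediate
13 | (3S)-5,7-bis(benzyloxy)-3-[5-(benzyloxy)-2,2-dimethyl-2H-chromen-8-yl]-2,3-dihydro-4H-chromen-4-one | CC1(C)C=Cc2c(OCc3ccccc3)ccc([C@H]3COc4cc(OCc5ccccc5)cc(OCc5ccccc5)c4C3=O)c2O1 | intermediate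
14 | (3S)-5,7-dihydroxy-3-(5-hydroxy-2,2-dimethyl-2H-chromen-8-yl)-2,3-dihydro-4H-chromen-4-one | CC1(C)C=Cc2c(O)ccc([C@H]3COc4cc(O)cc(O)c4C3=O)c2O1 | target

Total step count: 9. Longest linear sequence: 8 steps (3 to 14 through steps 2–9).

Steps most likely to fail

Step 8. The hindered aroylnickel may lose CO before it meets the radical, the benzylic chloride may ionise, dimerise or shed its β-aryloxy group before capture, or the ligand may discriminate the radical faces poorly. The fallback uses known chemistry, sets out from 9 and comes back at 13.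
- LiAlH4 (THF, 0 °C) reduces ketone and ester of 9 to the benzylic diol F1.
- Dess–Martin periodinane (CH2Cl2, NaHCO3) oxidises both carbinols to the keto aldehyde F2.
- A triazolium-derived N-heterocyclic carbene (precatalyst with DBU, THF) effects an intramolecular crossed benzoin reaction: the aldehyde-derived acyl anion equivalent adds to the aryl ketone, forming the same C3–C4 bond and giving the racemic 3-hydroxyisoflavanone F3.
- SmI2 (THF/MeOH, −78 °C) removes the α-hydroxyl to give the racemic tribenzyl isoflavanone F4.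
- RuCl(p-cymene)[(S,S)-TsDPEN] with HCO2H/Et3N reduces F4 by transfer hydrogenation under dynamic kinetic resolution (C3 epimerises under these conditions) to the cis-(3S,4S)-isoflavan-4-ol F5; the catalyst antipode is chosen to give this isomer.
- Base-free Dess–Martin oxidation at 0 °C returns 13.

Step 7. The nascent acid chloride may acylate the still-free benzylic hydroxyl (seven-membered lactone), and the electron-rich benzylic chloride may ionise during its formation. The fallback separates the two chlorinations, sets out from 11 and comes back at 12.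
- TBSCl (1 equiv) with imidazole in CH2Cl2 at 0 °C silylates the carboxyl group only, giving the silyl ester carbinol F6.
- The α-chloroenamine then converts the alcohol into the chloride while the acyl carbon stays unactivated, giving the chloro silyl ester F7.
- (COCl)2 with catalytic DMF exchanges the silyl ester for the acid chloride without releasing HCl, giving 12.

Step 9. Excess Lewis acid may ionise the aryl–O–CMe2 bond of the chromene or add HCl across its alkene, and the boron-chelated ketone may enolise and erode C3. The fallback is a staged deprotection without strong Lewis acid, sets out from 13 and ends at 14.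
- MgBr2·OEt2 (toluene/Et2O, rt) removes only the chelation-activated 5-O-benzyl group next to the C4 carbonyl, giving the 5-hydroxy dibenzyl ether F8.
- Pd(OAc)2 (cat.), Et3SiH and catalytic Et3N in CH2Cl2 cleave the two remaining benzyl ethers by silane hydrogenolysis, which should spare the alkene, giving the bis(triethylsilyl) ether F9.
- AcOH in THF/H2O at rt desilylates F9 to 14.

Further compounds
F1 | step 8 | rac-1-[5-(benzyloxy)-2,2-dimethyl-2H-chromen-8-yl]-2-[3,5-bis(benzyloxy)-2-(hydroxymethyl)phenoxy]ethan-1-ol | OCc1c(OCc2ccccc2)cc(OCc2ccccc2)cc1OCC(O)c1ccc(OCc2ccccc2)c2C=CC(C)(C)Oc12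
F2 | step 8 | 2,4-bis(benzyloxy)-6-{2-[5-(benzyloxy)-2,2-dimethyl-2H-chromen-8-yl]-2-oxoethoxy}benzaldehyde | O=Cc1c(OCc2ccccc2)cc(OCc2ccccc2)cc1OCC(=O)c1ccc(OCc2ccccc2)c2C=CC(C)(C)Oc12
F3 | step 8 | rac-5,7-bis(benzyloxy)-3-[5-(benzyloxy)-2,2-dimethyl-2H-chromen-8-yl]-3-hydroxy-2,3-dihydro-4H-chromen-4-one | CC1(C)C=Cc2c(OCc3ccccc3)ccc(C3(O)COc4cc(OCc5ccccc5)cc(OCc5ccccc5)c4C3=O)c2O1
F4 | step 8 | rac-5,7-bis(benzyloxy)-3-[5-(benzyloxy)-2,2-dimethyl-2H-chromen-8-yl]-2,3-dihydro-4H-chromen-4-one | CC1(C)C=Cc2c(OCc3ccccc3)ccc(C3COc4cc(OCc5ccccc5)cc(OCc5ccccc5)c4C3=O)c2O1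
F5 | step 8 | (3S,4S)-5,7-bis(benzyloxy)-3-[5-(benzyloxy)-2,2-dimethyl-2H-chromen-8-yl]-3,4-dihydro-2H-chromen-4-ol (cis) | CC1(C)C=Cc2c(OCc3ccccc3)ccc([C@H]3COc4cc(OCc5ccccc5)cc(OCc5ccccc5)c4[C@H]3O)c2O1
F6 | step 7 | tert-butyldimethylsilyl rac-2,4-bis(benzyloxy)-6-{2-[5-(benzyloxy)-2,2-dimethyl-2H-chromen-8-yl]-2-hydroxyethoxy}benzoate | CC(C)(C)[Si](C)(C)OC(=O)c1c(OCc2ccccc2)cc(OCc2ccccc2)cc1OCC(O)c1ccc(OCc2ccccc2)c2C=CC(C)(C)Oc12
F7 | step 7 | tert-butyldimethylsilyl rac-2,4-bis(benzyloxy)-6-{2-[5-(benzyloxy)-2,2-dimethyl-2H-chromen-8-yl]-2-chloroethoxy}benzoate | CC(C)(C)[Si](C)(C)OC(=O)c1c(OCc2ccccc2)cc(OCc2ccccc2)cc1OCC(Cl)c1ccc(OCc2ccccc2)c2C=CC(C)(C)Oc12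
F8 | step 9 | (3S)-7-(benzyloxy)-3-[5-(benzyloxy)-2,2-dimethyl-2H-chromen-8-yl]-5-hydroxy-2,3-dihydro-4H-chromen-4-one | CC1(C)C=Cc2c(OCc3ccccc3)ccc([C@H]3COc4cc(OCc5ccccc5)cc(O)c4C3=O)c2O1
F9 | step 9 | (3S)-5-hydroxy-7-[(triethylsilyl)oxy]-3-{2,2-dimethyl-5-[(triethylsilyl)oxy]-2H-chromen-8-yl}-2,3-dihydro-4H-chromen-4-one | CC1(C)C=Cc2c(O[Si](CC)(CC)CC)ccc([C@H]3COc4cc(O[Si](CC)(CC)CC)cc(O)c4C3=O)c2O1
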